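(The readings were generated by integration on assumed constants; the scatter is artificial.)

Each Xp made takes one Xa and one Xb, so under the overall equation the gap between Xa and Xb stays as charged while a flask runs. The zeta and delta flasks share that gap, 0.0600 M and 0.0600 M, so the zeta flask passes through the delta charge once it has used 0.150 M of each.

| setting | zeta | delta | eta | epsilon |
|---|---|---|---|---|
| Xa | 0.300 M | 0.150 M | 0.450 M | 0.900 M |
| Xb | 0.240 M | 0.0900 M | 0.240 M | 0.240 M |
| Xc | 0.00600 M | 0.00600 M | 0.00600 M | 0.00600 M |
| time |  |  |  | 3.9 min |

| zeta run: time / min | zeta run: [Xp] / M | delta run: time / min | delta run: [Xp] / M | eta run: time / min | eta run: [Xp] / M |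
|---|---|---|---|---|---|
| 0.49 | 0.0278 | 0.49 | 0.0167 | 0.49 | 0.0287 |
| 0.97 | 0.0507 | 0.97 | 0.0349 | 0.97 | 0.0568 |
| 1.5 | 0.0779 | 1.5 | 0.0497 | 1.5 | 0.0872 |
| 1.9 | 0.0988 | 1.9 | 0.0597 | 1.9 | 0.1085 |
| 2.4 | 0.1200 | 2.4 | 0.0710 | 2.4 | 0.1319 |
| 2.9 | 0.1429 | 2.9 | 0.0791 | 2.9 | 0.1505 |
| 3.4 | 0.1622 | 3.4 | 0.0837 | 3.4 | 0.1707 |
| 3.9 | 0.1783 | 3.9 | 0.0871 | 3.9 | 0.1861 |

(scatter of a reading: 9 × 10⁻⁴ M)

- reaction order in [Xa] at the outset, round the charge of the zeta run, defined at two percent of the Xa turned into Xp (one fixed amount of Xp, the same in the runs compared)
- reaction order in [Xb] at the outset, round the charge of the zeta run, defined at two percent of the Xa turned into Xp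
- the delta run starts with 0.150 M less of Xa and of Xb than the zeta run, and with no Xp. Compared where both hold the same amount of Xa, once fifteen percent of what the delta run was charged with has turned into Xp, is the delta run faster, slower or alike (within a tenth)?
- Xp in the epsilon run at 3.9 min, as a share of the Xa charged

- Overall: Xa + Xb -> Xp, with Xc as catalyst.
- Constant volume, constant temperature.
- What is held in complexes is read along with the free species.
- "The second partner" is Xb.
- An order is taken over about fifteen percent of the charge, up and down.

The bench rule says that a curve which starts straight stays straight until the scarcer partner is gone. In the epsilon flask that partner, the limiting reagent, is Xb, charged at 0.240 M, less than the 0.900 M of Xa, and its charge caps Xp at 26.7% of the Xa charged.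

To test the rule, we divide the Xb charge by the mean rate so far. In the eta flask, up to the final reading, this gives 5.03 min. We call this lifetime the Xb clock: the time the Xb charge would last at that mean rate. A straight line would keep the clock steady, but at the second reading the eta flask gave 4.10 min, so the clock has lengthened. The rule therefore stops working before Xb is gone: at the final reading 22.5% of the eta Xb charge is still there.

Raising Xa by a factor of 1.50 from zeta to eta shortens the final clock from 5.25 min to 5.03 min, a small change. We therefore keep the eta clock for the epsilon flask, which gives Xp at 20.7% of the Xa charged, below the cap.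

Mean rates up to the second reading, zeta against eta, give us a reading of the order in Xa of 0.280. No run changes Xb alone, but comparing delta with zeta and removing that Xa effect leaves about 0.183 in Xb. Across the readings on either side of the asked point, the delta flask has a slope of 0.0379 M min⁻¹ and the zeta flask one of 0.0322 M min⁻¹. They differ by 0.00572 M min⁻¹, and each slope carries a scatter near 0.00255 M min⁻¹, so we cannot tell them apart and answer alike.

The forecast gives 0.2 and 0.15 for the orders, alike for the comparison and 21.4% for the share, a little above our 20.7%, and reads the flask as “near-saturated catalysis”.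

The flask gives 15.2% for the epsilon share, orders of 0.66 in Xa and −0.17 in Xb, and alike for delta against zeta. Its equations are:

    Xc + Xa → Q + Xh (144.6 M⁻¹ min⁻¹)
    Q + Xb → Xp + Xc (714.0 M⁻¹ min⁻¹)
    Xc + Xa ⇌ Xc.Xa, settled at all times (4.100 M⁻¹)
    Xa + Xb ⇌ Xa.Xb, settled at all times (21.40 M⁻¹)

At equal Xp, the eta rate stands at 1.1 times the zeta rate. The epsilon clock at 3.9 min reads 6.86 min, longer than the 5.03 min of the eta flask at the same time. In the delta flask the Xp made comes to half of the substrate charged at 2.64 min, and its clock there reads 3.16 min.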